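(Readings and results were generated by integration for an exercise.)

Early in the violet run, at 30.0 min, the product's excess reads ε = 28.9%, higher than the 23.7% at 120 min. Meanwhile left-handed substrate makes up 50.2% of the unreacted substrate at 60.0 min in violet, so there the exchange keeps up.

| flask | left-handed substrate | right-handed substrate | reagent | racemization catalyst | precatalyst | remark | time |
|---|---|---|---|---|---|---|---|
| violet | 20 mM | 20 mM | 60 mM | 40 µM | 0.20 mM | the very flask that is asked about, followed so far |  |
| amber | 20 mM | 20 mM | 40 mM | 40 µM | 0.20 mM | run made earlier |  |
| flask | 20 mM | 20 mM | 60.0 mM | 40 µM | 0.20 mM |  | 6.0 h |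

- violet (time / min: left-handed product / %, right-handed product / %, left-handed substrate / %): 6.00: 1.4, 0.9, 49.4; 15.0: 7.8, 4.1, 44.1; 30.0: 18.5, 10.2, 35.2; 50.0: 31.7, 18.0, 25.1; 60.0: 36.5, 21.3, 21.2; 80.0: 43.5, 26.0, 15.7; 120: 50.3, 31.0, 8.4
- amber (time / h: left-handed product / %, right-handed product / %, left-handed substrate / %): 0.333: 8.0, 4.2, 43.4; 0.500: 13.3, 7.1, 39.9; 0.833: 22.8, 13.1, 31.4; 1.33: 33.2, 19.6, 23.7; 2.00: 40.7, 25.2, 17.4; 3.00: 45.3, 29.0, 12.8; 4.00: 48.2, 32.8, 9.7

(standard deviation of a reading: 0.3 percentage points)

1. left-handed product and right-handed product together, in percent of the left-handed substrate and right-handed substrate charged together, at 6.0 h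
2. excess of left-handed product over right-handed product in the product at 6.0 h
3. whether the exchange between left-handed substrate and right-handed substrate keeps pace with the reaction: how far the product's excess at 6.0 h gets from its value without exchange to its value with instant exchange (above 80% keeps pace, below 20% hardly takes part, else lags behind)

- free catalyst is single-handed; left-handed substrate and right-handed substrate are mirror images of each other, charged as a racemate, each of them at the stated concentration
- the numbers in the tables scatter with a standard deviation of 0.3 percentage points
- an excess is the difference of the two amounts in percent of their sum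
- an excess is below zero if the other one leads

Two times are compared here. Left-handed substrate in violet, read from 60.0 min to 120 min, gives a making half-life t_m = 0.749 h. For the second, this reckoning assumes that product passes first-order into its mirror image, while new product arrives at ε, the excess under kinetic control. Between 2.00 h and 4.00 h the amber run makes 15 percentage points of product, yet its difference D, left-handed minus right-handed product, reads near 16 points at both ends of that stretch. The missing difference, over mean D and the interval, gives the fading rate λ = 0.145 h⁻¹, a reading with a half-life t_f = 4.79 h.

Because t_f is 6.40 times t_m, the 18.7% of violet's charge not yet product at 120 min may count as laid down at once at that time, which fades it too long. This gives both products together at y = 99.5% and an excess of 13.9%. The forecast gives y = 98%, an excess of 20.8% and the exchange keeps pace, holding that “The catalyst's handedness appears to erode”, and its excess stands above this reckoning.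

The flask gives 98.8%, an excess of 14.2%, and the exchange keeps pace, 99.2% of the way.

    reagent ⇌ dormant form (K = 0.460, k = 7.00 × 10⁻⁴ s⁻¹)
    precatalyst → free catalyst (k = 6.50 × 10⁻⁴ s⁻¹)
    left-handed product ⇌ right-handed product (k = 2.00 × 10⁻⁵ s⁻¹)
    reagent + free catalyst + left-handed substrate → free catalyst + left-handed product (k = 79.0 L² mol⁻² s⁻¹)
    left-handed substrate + racemization catalyst ⇌ right-handed substrate + racemization catalyst, rate k5*[racemization catalyst]*[left-handed substrate] forward; the back reaction follows from the equilibrium constant (k = 320 L mol⁻¹ s⁻¹)
    reagent + free catalyst + right-handed substrate → free catalyst + right-handed product (k = 44.0 L² mol⁻² s⁻¹)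

At 6.00 h in the flask, each step taken net, left-handed product is made more slowly than it is used up, at a ratio of 0.470. The neighbour flask with 24 mM of reagent reaches 58.2% with an excess of 15.0% at 6.0 h; at λ = 0.145 h⁻¹, ε fades to that excess in 4.52 h.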